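All runs are simulated for substances that don't exist.

**The question.** If flasks are to be ranked by final target, the first thing to reckon is how much turnover each one is allowed.

all flasks: starting material 0.15 M; reagent 0.225 M
- Wednesday's: free catalyst 0.55 mM; temperature 30 °C; run made earlier
- Thursday's: free catalyst 2.2 mM; temperature 41 °C; run made earlier
- south-east: free catalyst 3.0 mM; at 25 °C until 12 min, from then on at 45 °C; time 25 min
- south: free catalyst 0.80 mM; at 25 °C throughout; time 100 min

| run | time / min | target / % | starting material / % |
|---|---|---|---|
| Wednesday's | 2.50 | 2.6 | 97.7 |
| Wednesday's | 5.00 | 5.2 | 94.5 |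
| Wednesday's | 8.00 | 7.2 | 90.5 |
| Wednesday's | 10.0 | 9.1 | 88.0 |
| Wednesday's | 12.0 | 10.8 | 84.5 |
| Thursday's | 0.417 | 0.8 | 99.0 |
| Thursday's | 1.33 | 1.6 | 97.2 |
| Thursday's | 2.50 | 3.2 | 96.6 |
| Thursday's | 4.00 | 5.2 | 92.6 |
| Thursday's | 5.00 | 6.3 | 90.0 |

(standard deviation of a reading: 0.5 percentage points)

* the flask that ends with the higher amount of target, in percent of the starting material charged, or "neither" when 2 percentage points or less lies between them (south-east / south / neither)
* final target, as a percentage of the starting material charged, in south-east
* final target, as a percentage of the starting material charged, in south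

- the numbers in the tables scatter with a standard deviation of 0.5 percentage points
- candidate steps: reagent + catalyst intermediate A <-> catalyst intermediate B; starting material + released group -> side product; starting material + free catalyst <-> catalyst intermediate A; catalyst intermediate B <-> released group + catalyst intermediate C; catalyst intermediate D -> free catalyst + target; catalyst intermediate C -> catalyst intermediate D

**Turnover rate.** Target per free catalyst charged and per minute, the turnover frequency n, reads 2.45 /min at 30 °C in Wednesday's run and 0.859 /min at 41 °C in Thursday's, so n is lower in the warmer run. In powers of ten the fall is 0.455 over that span. Taken as a straight line in the logarithm, with rate in step with catalyst, this reckoning gives 3.96 /min at 25 °C and 0.586 /min at 45 °C.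

**The ladder.** At the rate reckoned for 25 °C, one turnover takes 0.253 min. The next rung is the catalyst time, c(starting material)/(n·c(free catalyst)), in which turnover at the early rate would equal the charge. It is 12.6 min for cold south-east, 47.4 min for south and 85.3 min for warm south-east. The side clock comes from the gap between starting material lost and target: it is the time at which that gap would equal target, if their ratio grows in step with time. It reads 27.6 min on Wednesday and 8.51 min on Thursday, shorter in the warmer run. The catalyst time reckoned for warm south-east is far longer than Thursday's clock.

**Turnover allowance.** Flask time divided by catalyst time, summed over the temperature stages, gives south-east 1.10. This is the turnover allowance, the multiple of the charge that the catalyst could turn over if its early rate held. South gets 2.11, about twice as much, so this reckoning ranks south ahead.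

**The forecast.** It names south, with 54% in south-east and 60% in south, holding that “Heating then favours the side reaction”.

**The result.** South-east ends at 53.0% and south at 60.3%, so the flask with more target is south. The steps were:

    reagent + catalyst intermediate A ⇌ catalyst intermediate B (K = 1.00 /M, k = 7.60 /M/s, Ea = 55.0 kJ/mol, ΔH = −90.0 kJ/mol)
    starting material + released group → side product (k = 0.00790 /M/s, Ea = 75.0 kJ/mol)
    starting material + free catalyst ⇌ catalyst intermediate A (K = 4.50 /M, k = 2.30 /M/s, Ea = 35.0 kJ/mol, ΔH = −82.0 kJ/mol)
    catalyst intermediate B ⇌ released group + catalyst intermediate C (K = 2.80 M, k = 1.00 /s, Ea = 68.0 kJ/mol, ΔH = −36.0 kJ/mol)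
    catalyst intermediate D → free catalyst + target (k = 0.780 /s, Ea = 78.0 kJ/mol)
    catalyst intermediate C → catalyst intermediate D (k = 2.20 /s, Ea = 73.0 kJ/mol)
    (constants at 25 °C)

**The allowance used.** South-east holds 51.1% target at 12.0 min and 53.0% at 25.0 min, while its side product goes from 11.8% to 38.4%. Of its allowance of 1.10, the cold stage supplied 0.949. The neighbour flask with 7.5 × 10⁻⁴ M of free catalyst, otherwise south-east, has an allowance of 0.275, and it ends with 19.9% target beside 60.9% starting material.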